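## Retrosynthetic overview

- The only ring, the 2,3-dihydro-4H-pyran-4-one (O1, C2, C3, C4=O, C5, C6), is closed last at O1–C6 by gold-catalysed 6-endo-dig addition of a β-hydroxyl to an ynone.
- The ynone (C4–C5 bond) comes from a Weinreb amide and prop-1-ynylmagnesium bromide.
- The strategy rests on the single stereocentre C2: a carbinol carbon bonded to O1 and lying β to the C4 carbonyl (C2–C3–C4). This is the C3 carbinol of a β-hydroxy ester, set by enzymatic reduction of the matching β-keto ester.
- The β-keto ester is made in one operation from gondoic acid and a malonate half ester. Gondoic acid brings the whole C19 side chain with the Z-alkene already in place.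

Key step: step 2

Assumption: the ketoreductase is taken from a commercial screening panel that holds enzymes of both facial preferences. The member that gives the (3R)-alcohol is found by screening and is not named here.

## Route

Step 1
Reactants: 1 (Z)-icos-11-enoic acid (gondoic acid); 2 potassium ethyl malonate
Product: 5 ethyl (Z)-3-oxodocos-13-enoate, via acyl imidazolide 3 (not isolated), via acylmalonate half ester 4 (not isolated)
Conditions: CDI, THF, rt; then 2, MgCl2, Et3N, MeCN/THF, rt; 1 M HCl work-up
Reagents that add atoms: potassium ethyl malonate (2), CCOC(=O)CC(=O)[O-].[K+]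
Why: Masamune–Brooks homologation, in which the magnesium enolate of the malonate half ester is C-acylated by the acyl imidazolide and the adduct loses CO2 on acidification, under near-neutral conditions that cannot move or isomerise the Z-alkene.

Step 2
Reactants: 5 ethyl (Z)-3-oxodocos-13-enoate
Product: 6 ethyl (3R,13Z)-3-hydroxydocos-13-enoate
Conditions: (R)-selective NADPH-dependent ketoreductase (chosen by panel screen), NADP+ (cat.), iPrOH (20% v/v), KH2PO4/K2HPO4 buffer pH 7.0, MgSO4 (2 mM), Triton X-100 (1% w/v), 30 °C
Reagents that add atoms: none
Why: The NADPH-bound ketoreductase holds the keto ester so that the nicotinamide hydride is delivered to one enantioface of the C3 carbonyl while an active-site acid protonates the oxygen, and NADP+ is re-reduced in situ at the expense of isopropanol, which is oxidised to acetone. The closest known reaction type is the ketoreductase reduction of long-chain aliphatic β-keto esters such as 3-oxotetradecanoates to single-enantiomer β-hydroxy esters. No ring is closed and no skeletal bond is formed; only the C3–H bond is made. The new stereocentre C3 (the later ring C2) is controlled by the enzyme pocket alone, which tells the short CH2CO2Et arm from the C19 alkenyl arm, so the (3R) sense is fixed by the choice of enzyme and not by any substrate bias. The step needs enantiofacial selectivity and chemoselectivity for the ketone over the ester and the C13=C14 Z-alkene, and an enzymatic hydride transfer at pH 7 and 30 °C does not reduce or isomerise an isolated olefin and hydrolyses the ester only slowly. The lipophilic tail is kept accessible to the enzyme by the isopropanol cosolvent and the non-ionic surfactant.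

Step 3
Reactants: 6 ethyl (3R,13Z)-3-hydroxydocos-13-enoate
Product: 7 ethyl (3R,13Z)-3-[(tert-butyldimethylsilyl)oxy]docos-13-enoate
Conditions: TBSCl, imidazole, DMAP (cat.), CH2Cl2, rt
Reagents that add atoms: tert-butyldimethylsilyl chloride, CC(C)(C)[Si](C)(C)Cl
Why: Standard imidazole-promoted silylation of a secondary alcohol, which masks the hydroxyl for the two organomagnesium steps and does not touch the C3 configuration.

Step 4
Reactants: 7 ethyl (3R,13Z)-3-[(tert-butyldimethylsilyl)oxy]docos-13-enoate
Product: 8 (3R,13Z)-3-[(tert-butyldimethylsilyl)oxy]-N-methoxy-N-methyldocos-13-enamide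
Conditions: MeNHOMe·HCl, iPrMgCl, THF, −20 → 0 °C; aq. NH4Cl
Reagents that add atoms: N,O-dimethylhydroxylamine hydrochloride, CNOC.Cl
Why: Direct ester aminolysis by the chloromagnesium amide of N,O-dimethylhydroxylamine (Weinreb amide formation), a weakly basic nucleophile that attacks the ester carbonyl faster than it deprotonates C2, so the β-silyloxy group is not eliminated.

Step 5
Reactants: 8 (3R,13Z)-3-[(tert-butyldimethylsilyl)oxy]-N-methoxy-N-methyldocos-13-enamide; 9 prop-1-ynylmagnesium bromide
Product: 10 (6R,16Z)-6-[(tert-butyldimethylsilyl)oxy]pentacos-16-en-2-yn-4-one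
Conditions: 9 (0.5 M in THF), THF, 0 °C; aq. NH4Cl
Reagents that add atoms: prop-1-ynylmagnesium bromide (9), CC#C[Mg]Br
Why: Weinreb ketone synthesis, in which the alkynyl Grignard reagent adds once to give a magnesium-chelated tetrahedral intermediate that collapses to the ynone only on work-up, so no second addition occurs.

Step 6
Reactants: 10 (6R,16Z)-6-[(tert-butyldimethylsilyl)oxy]pentacos-16-en-2-yn-4-one
Product: 11 (6R,16Z)-6-hydroxypentacos-16-en-2-yn-4-one
Conditions: aq. HF (48%), MeCN/CH2Cl2, 0 °C → rt
Reagents that add atoms: none
Why: Fluoride-driven Si–O cleavage under acidic, non-basic conditions, which frees the alcohol without the base-induced β-elimination that a β-oxygenated ynone would suffer and leaves the alkene and the C–O stereocentre alone.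

Step 7
Reactants: 11 (6R,16Z)-6-hydroxypentacos-16-en-2-yn-4-one
Product: 12 (2R)-6-methyl-2-[(10Z)-nonadec-10-en-1-yl]-2,3-dihydro-4H-pyran-4-one
Conditions: Ph3PAuCl (5 mol%), AgOTf (5 mol%), CH2Cl2, rt, dark
Reagents that add atoms: none
Why: Cationic Ph3PAu+ (monovalent gold) π-activates the ynone triple bond so that the hydroxyl adds to the alkyne carbon β to the carbonyl (chain C2, ring C6) in a 6-endo-dig hydroalkoxylation followed by protodeauration, the known cycloisomerisation of β-hydroxy ynones to 2,3-dihydro-4H-pyran-4-ones, which forms only the O1–C6 bond and so keeps the (R) centre and the isolated Z-alkene intact.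

## Compound list

1 | (Z)-icos-11-enoic acid (gondoic acid) | CCCCCCCC/C=C\CCCCCCCCCC(=O)O | starting material
2 | potassium ethyl malonate (potassium 3-ethoxy-3-oxopropanoate) | CCOC(=O)CC(=O)[O-].[K+] | starting material
3 | 1-[(11Z)-icos-11-enoyl]-1H-imidazole (acyl imidazolide) | CCCCCCCC/C=C\CCCCCCCCCC(=O)n1ccnc1 | intermediate
4 | (13Z)-2-(ethoxycarbonyl)-3-oxodocos-13-enoic acid (acylmalonate half ester, present as its magnesium chelate, no fixed configuration at C2) | CCCCCCCC/C=C\CCCCCCCCCC(=O)C(C(=O)O)C(=O)OCC | intermediate
5 | ethyl (Z)-3-oxodocos-13-enoate | CCCCCCCC/C=C\CCCCCCCCCC(=O)CC(=O)OCC | intermediate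
6 | ethyl (3R,13Z)-3-hydroxydocos-13-enoate | CCCCCCCC/C=C\CCCCCCCCC[C@@H](O)CC(=O)OCC | intermediate
7 | ethyl (3R,13Z)-3-[(tert-butyldimethylsilyl)oxy]docos-13-enoate | CCCCCCCC/C=C\CCCCCCCCC[C@@H](O[Si](C)(C)C(C)(C)C)CC(=O)OCC | intermediate
8 | (3R,13Z)-3-[(tert-butyldimethylsilyl)oxy]-N-methoxy-N-methyldocos-13-enamide | CCCCCCCC/C=C\CCCCCCCCC[C@@H](O[Si](C)(C)C(C)(C)C)CC(=O)N(C)OC | intermediate
9 | prop-1-ynylmagnesium bromide | CC#C[Mg]Br | starting material
10 | (6R,16Z)-6-[(tert-butyldimethylsilyl)oxy]pentacos-16-en-2-yn-4-one | CCCCCCCC/C=C\CCCCCCCCC[C@@H](O[Si](C)(C)C(C)(C)C)CC(=O)C#CC | intermediate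
11 | (6R,16Z)-6-hydroxypentacos-16-en-2-yn-4-one | CCCCCCCC/C=C\CCCCCCCCC[C@@H](O)CC(=O)C#CC | intermediate
12 | (2R)-6-methyl-2-[(10Z)-nonadec-10-en-1-yl]-2,3-dihydro-4H-pyran-4-one | CCCCCCCC/C=C\CCCCCCCCC[C@@H]1CC(=O)C=C(C)O1 | target

## Step count and risk

Total step count: 7
Longest linear sequence: 7 steps (1 → 12)

Steps most likely to fail:

1. Step 2. The waxy C22 substrate may partition away from the enzyme so that conversion stalls, or no enzyme in the panel may combine acceptance of the C19 tail with high (R) facial selectivity. The fallback replaces biocatalysis by homogeneous asymmetric hydrogenation (Noyori type). It sets out from 5 and comes back at 6. Compound 5 is hydrogenated with RuCl2[(R)-BINAP], made in situ from [RuCl2(C6H6)]2 and (R)-BINAP, under H2 (4 atm) in EtOH at 50 °C. The keto ester chelates ruthenium through both carbonyls, and (R)-BINAP is expected to give the (3R)-alcohol by analogy with simple alkyl β-keto esters. The C13=C14 olefin has no neighbouring coordinating group and should react much more slowly than the chelated ketone; low pressure and a stop at full ketone conversion guard against its reduction or Z/E isomerisation. This fallback makes no compound outside the list (F0).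

2. Step 6. Silyl removal next to an ynone may trigger β-elimination of the C6 oxygen to a conjugated enynone, or addition of fluoride or water to the triple bond. The fallback drops the silyl group altogether. It sets out from 6 and comes back at 11, skipping 7, 8 and 10. Compound 6 is treated with MeNHOMe·HCl and iPrMgCl (one extra equivalent for the hydroxyl) in THF at −20 °C to give (3R,13Z)-3-hydroxy-N-methoxy-N-methyldocos-13-enamide F1. F1 is then treated with an excess of 9 in THF at 0 °C. The first equivalent forms the magnesium alkoxide, and the next adds to the amide to give a chelated tetrahedral intermediate, which is stable to retro-aldol cleavage and elimination until the NH4Cl quench releases 11.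

3. Step 7. Under the Lewis-acidic gold/silver conditions the β-hydroxy ynone may dehydrate, close in the 5-exo mode, or be hydrated by adventitious water, and the cationic gold species may decompose before turnover is complete. The fallback is a metal-free, two-stage addition–elimination closure. It sets out from 11 and comes back at 12. Diethylamine in EtOH at rt adds in conjugate fashion to the ynone to give the vinylogous amide (2E,6R,16Z)-2-(diethylamino)-6-hydroxypentacosa-2,16-dien-4-one F2. Trifluoroacetic acid in CH2Cl2 then protonates the enaminone, the hydroxyl adds to the iminium carbon, and diethylamine is expelled to give 12. This is the same type of closure by which amino- and alkoxy-substituted aldol adducts of oxygenated dienes are turned into dihydropyranones.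

## Further compounds

F0 | step 2 | none | none
F1 | step 6 | (3R,13Z)-3-hydroxy-N-methoxy-N-methyldocos-13-enamide | CCCCCCCC/C=C\CCCCCCCCC[C@@H](O)CC(=O)N(C)OC
F2 | step 7 | (2E,6R,16Z)-2-(diethylamino)-6-hydroxypentacosa-2,16-dien-4-one | CCCCCCCC/C=C\CCCCCCCCC[C@@H](O)CC(=O)/C=C(\C)N(CC)CC
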